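The cyclopentenone is disconnected to a 4-pyranone: within the five-membered ring, the C4 oxygen, the C1 carbonyl and the C2=C3 alkene are read as ring oxygen, carbonyl and one enol-ether alkene of the heterocycle, whose 3-position (future quaternary carbinol C5) carries the (S)-configured C6 side chain as its tert-butyl carbonate. Irradiation should contract the pyranone to the carbocycle (new C3–C4 bond) while the carbonate oxygen is delivered to C5, so that the ring, the trans C4/C5 oxygen pair and the C5 quaternary centre arise in one operation as a spiro cyclic carbonate. The C6 centre, set by oxazaborolidine-catalysed ketone reduction, is the only source of asymmetry; carbonate methanolysis and diacetylation complete the route.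

Key step: step 6

Remark: atom labels C1–C6 are those of the target (C1 ketone, C2=C3, C4 acetoxy methine, C5 carbinol, C6 side-chain methine). The target is read as 4R,5S,6S (C4 and C5 oxygens trans, C6 cis to the C4 oxygen), and the structures of the key-step precursor and product were found consistent with this. The CIP letter of C5 differs between the cyclic carbonate and the triol without any change of geometry.

Step 1
Reactants: 1 2,3-dihydro-4H-pyran-4-one; 2 pentadecanal
Product: 4 3-(1-hydroxypentadecyl)-2,3-dihydro-4H-pyran-4-one (racemic syn/anti mixture), via lithium 2H-pyran-4-olate 3 (not isolated)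
Conditions: LiN(iPr)2 (commercial solution, 1.1 equiv), THF, −78 °C; then 2, −78 °C; aq. NH4Cl
Reagents that add atoms: none
Why: Kinetic deprotonation of the vinylogous ester at its α′ methylene (C3 of the ring) gives cross-conjugated lithium dienolate 3, which should add to the aldehyde in a directed aldol addition; the two stereocentres formed are left uncontrolled because both are erased in steps 2 to 4.

Step 2
Reactants: 4 3-(1-hydroxypentadecyl)-2,3-dihydro-4H-pyran-4-one
Product: 5 3-pentadecanoyl-2,3-dihydro-4H-pyran-4-one (racemic, largely enolised)
Conditions: Dess–Martin periodinane (1.2 equiv), CH2Cl2, 0 °C to rt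
Reagents that add atoms: none
Why: Dess–Martin oxidation is the standard neutral method for turning a β-hydroxy ketone into a 1,3-diketone without retro-aldol cleavage, and the small excess should spare the doubly activated C3–H.

Step 3
Reactants: 5 3-pentadecanoyl-2,3-dihydro-4H-pyran-4-one
Product: 6 3-pentadecanoyl-4H-pyran-4-one
Conditions: DDQ (1.1 equiv), 1,4-dioxane, rt
Reagents that add atoms: none
Why: Quinone dehydrogenation of an enolised β-dicarbonyl compound: hydride abstraction from the oxygen-bearing ring CH2 next to the enol and loss of a proton should give the fully unsaturated 4-pyranone, the same change as the chromanone-to-chromone oxidation.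

Step 4
Reactants: 6 3-pentadecanoyl-4H-pyran-4-one
Product: 7 3-[(1S)-1-hydroxypentadecyl]-4H-pyran-4-one
Conditions: (R)-2-methyl-CBS-oxazaborolidine [(3aR)-1-methyl-3,3-diphenyltetrahydro-1H,3H-pyrrolo[1,2-c][1,3,2]oxazaborole] (0.2 equiv), BH3·SMe2 (0.7 equiv), THF, −30 °C, slow addition of 6; MeOH quench
Reagents that add atoms: none
Why: Corey–Bakshi–Shibata reduction: with the planar pyranonyl group as the large and the primary alkyl chain as the small substituent, the (R)-catalyst should deliver hydride to the face that gives the (S)-carbinol, as with aryl alkyl ketones, while the ring carbonyl, a doubly vinylogous ester, should not be reduced at this temperature.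

Step 5
Reactants: 7 3-[(1S)-1-hydroxypentadecyl]-4H-pyran-4-one; 8 di-tert-butyl dicarbonate
Product: 9 tert-butyl (1S)-1-(4-oxo-4H-pyran-3-yl)pentadecyl carbonate
Conditions: DMAP (0.1 equiv), CH2Cl2, 0 °C to rt
Reagents that add atoms: none
Why: DMAP-catalysed O-tert-butoxycarbonylation of a secondary allylic alcohol, as used for Baylis–Hillman-type carbonates, acylates oxygen without touching the C6–O bond, so the (S)-configuration is retained.

Step 6
Reactants: 9 tert-butyl (1S)-1-(4-oxo-4H-pyran-3-yl)pentadecyl carbonate
Product: 12 (4S,5R,9R)-9-hydroxy-4-tetradecyl-1,3-dioxaspiro[4.4]non-7-ene-2,6-dione, via oxirane-fused oxyallyl zwitterion 10 (not isolated), via tert-butoxydioxolanylium alkoxide 11 (not isolated)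
Conditions: hν (254 nm, low-pressure Hg lamp, quartz), (CF3)2CHOH, 3 mM, Ar, 10 °C, stopped when 9 is consumed
Reagents that add atoms: none
Why: Proposed new method: excitation of the pyranone should induce 4π electrocyclization between its two oxygen-bearing carbons (target C3 and C4) to give, reversibly and on either face, the oxirane-fused oxyallyl zwitterion 10; the carbonate carbonyl oxygen then adds to the substituted allyl terminus C5 from the face opposite the oxirane, the enolate so formed opens the oxirane to the C4 alkoxide and the C2=C3 enone, and the tert-butoxydioxolanylium ion 11 collapses by loss of isobutene with protonation of the alkoxide. The closest known reaction type is the photochemical contraction of 4-pyranones to 4-hydroxycyclopent-2-enones in which the zwitterion is captured by a hydroxylic solvent or by a tethered hydroxyl or carboxyl group, combined here with the neighbouring-group capture of cations by tert-butyl carbonates familiar from halocyclisations. The carbocycle is closed by the electrocyclization (C3–C4 bond, transient fused oxirane) and the dioxolanone by a 5-exo-trig attack of oxygen on C5. C4 keeps the former ring oxygen on the face where the oxirane formed, and C5 is set relative to it by the anti attack, which gives the trans C4–O/C5–O pair with C6 cis to the C4 oxygen. The sense relative to C6 should come from allylic 1,3-strain in the closure: when the C6–H bond eclipses the C5–C1 bond next to the oxyallyl oxygen, the carbonate of the (S)-centre can reach only one face of C5, so only the zwitterion with the oxirane on the other face is drained, and this leads to the 4R,5S,6S series. The step needs regioselectivity (oxygen at C5 and not at C2), secured by the short tether, and chemoselectivity against solvent capture, secured by the non-nucleophilic, ionising solvent.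

Step 7
Reactants: 12 (4S,5R,9R)-9-hydroxy-4-tetradecyl-1,3-dioxaspiro[4.4]non-7-ene-2,6-dione
Product: 14 (4R,5S)-4,5-dihydroxy-5-[(1S)-1-hydroxypentadecyl]cyclopent-2-en-1-one, via C6 methyl carbonate 13 (not isolated)
Conditions: K2CO3 (0.2 equiv), MeOH, 0 °C; AcOH to pH 7
Reagents that add atoms: none
Why: Base-catalysed transesterification: the cyclic carbonate is activated as the ester of an α-ketol, so methoxide should open it at 0 °C with the C5 oxygen as leaving group to give methyl carbonate 13, which is cleaved in turn to the triol and dimethyl carbonate without touching a stereocentre.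

Step 8
Reactants: 14 (4R,5S)-4,5-dihydroxy-5-[(1S)-1-hydroxypentadecyl]cyclopent-2-en-1-one
Product: 15 (4R,5S)-4-acetoxy-5-[(1S)-1-acetoxypentadecyl]-5-hydroxycyclopent-2-en-1-one (the target)
Conditions: Ac2O (4 equiv), pyridine, 0 °C to rt
Reagents that add atoms: acetic anhydride, CC(=O)OC(C)=O
Why: Acetylation with acetic anhydride in pyridine should esterify the two secondary hydroxyls, whereas the hindered tertiary α-ketol hydroxyl at C5 is not expected to react without an acyl-transfer catalyst, and the 4-acetoxy enone cannot eliminate because C5 bears no hydrogen.

Compound list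
1 | 2,3-dihydro-4H-pyran-4-one | O=C1CCOC=C1 | starting material
2 | pentadecanal | CCCCCCCCCCCCCCC=O | starting material
3 | lithium 2H-pyran-4-olate (dienolate of 1 deprotonated at C3; not isolated) | [Li+].[O-]C1=CCOC=C1 | intermediate
4 | 3-(1-hydroxypentadecyl)-2,3-dihydro-4H-pyran-4-one (racemic mixture of syn and anti diastereomers) | CCCCCCCCCCCCCCC(O)C1COC=CC1=O | intermediate
5 | 3-pentadecanoyl-2,3-dihydro-4H-pyran-4-one (racemic, keto form drawn) | CCCCCCCCCCCCCCC(=O)C1COC=CC1=O | intermediate
6 | 3-pentadecanoyl-4H-pyran-4-one | CCCCCCCCCCCCCCC(=O)C1=COC=CC1=O | intermediate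
7 | 3-[(1S)-1-hydroxypentadecyl]-4H-pyran-4-one | CCCCCCCCCCCCCC[C@H](O)C1=COC=CC1=O | intermediate
8 | di-tert-butyl dicarbonate | CC(C)(C)OC(=O)OC(=O)OC(C)(C)C | starting material
9 | tert-butyl (1S)-1-(4-oxo-4H-pyran-3-yl)pentadecyl carbonate | CCCCCCCCCCCCCC[C@H](OC(=O)OC(C)(C)C)C1=COC=CC1=O | intermediate
10 | oxirane-fused oxyallyl zwitterion (6-oxabicyclo[3.1.0]hexane core; oxirane across C3–C4 on the face that becomes the C4–O face of 12; oxyallyl unit C2–C1(O−)–C5(+); (S)-configured tert-butoxycarbonyloxy side chain on C5; not isolated) | CCCCCCCCCCCCCC[C@H](OC(=O)OC(C)(C)C)[C+]1C([O-])=C[C@H]2O[C@@H]12 | intermediate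
11 | 2-tert-butoxy-1,3-dioxolan-2-ylium C4-alkoxide zwitterion with the spiro skeleton and configuration of 12 (not isolated) | CCCCCCCCCCCCCC[C@@H]1O[C+](OC(C)(C)C)O[C@@]12C(=O)C=C[C@H]2[O-] | intermediate
12 | (4S,5R,9R)-9-hydroxy-4-tetradecyl-1,3-dioxaspiro[4.4]non-7-ene-2,6-dione (spiro C5/C6 cyclic carbonate; C4–OH trans to the C5 oxygen and cis to C6) | CCCCCCCCCCCCCC[C@@H]1OC(=O)O[C@@]12C(=O)C=C[C@H]2O | intermediate
13 | methyl (1S)-1-[(1R,5R)-1,5-dihydroxy-2-oxocyclopent-3-en-1-yl]pentadecyl carbonate (not isolated) | CCCCCCCCCCCCCC[C@H](OC(=O)OC)[C@@]1(O)C(=O)C=C[C@H]1O | intermediate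
14 | (4R,5S)-4,5-dihydroxy-5-[(1S)-1-hydroxypentadecyl]cyclopent-2-en-1-one | CCCCCCCCCCCCCC[C@H](O)[C@@]1(O)C(=O)C=C[C@H]1O | intermediate
15 | (4R,5S)-4-acetoxy-5-[(1S)-1-acetoxypentadecyl]-5-hydroxycyclopent-2-en-1-one | CCCCCCCCCCCCCC[C@H](OC(C)=O)[C@@]1(O)C(=O)C=C[C@H]1OC(C)=O | target

Total step count: 8. Longest linear sequence: 8 steps (from 1 or 2 to 15).

Steps most likely to fail

1. Step 6. The carbonate carbonyl oxygen may be too weak a nucleophile to intercept the short-lived zwitterion, so that reversion, rearrangement to the isomeric 2-pyranone or slow solvolysis of the allylic carbonate in the fluorinated alcohol takes over. Alternatively, closure may occur on both ring faces if the C6 centre exerts too little facial bias, which would give the C6-epimeric series alongside the wanted one. The tert-butyl carbonate is kept as the trapping group because dealkylation of the dioxolanylium ion makes the capture irreversible. Fallback with known chemistry: it sets out from 7 and comes back at 14. Free alcohol 7 would be irradiated at 254 nm in MeCN/H2O, so that water captures the zwitterion in the established solvent-capture mode. Hydroxyl should enter at the more substituted allyl terminus anti to the oxirane and give triol 14 directly, and steps 5 to 7 are then bypassed. Facial and regioisomeric adducts would have to be removed by chromatography. No compound outside the list is made (F0).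

2. Step 4. The basic ring carbonyl may sequester borane and the oxazaborolidine, so that uncatalysed hydride transfer or conjugate hydride delivery to the ring C2 competes and the enantiomeric purity of the carbinol is eroded. Fallback: it sets out from 6 and comes back at 7. Luche reduction (NaBH4, CeCl3·7H2O, MeOH, −78 °C) should favour 1,2-attack at the exocyclic ketone and give racemic 3-(1-hydroxypentadecyl)-4H-pyran-4-one F1. Its enantiomers would be separated by preparative HPLC on a chiral stationary phase (amylose tris(3,5-dimethylphenylcarbamate)) to give 7.

3. Step 7. Under basic methanolysis the free C4 alkoxide may trigger retro-aldol opening of the ring (C4–C5 cleavage), or methoxide may add to the enone, leading to decomposition or epimerisation before the carbonate is fully cleaved. Fallback: it sets out from 12 and comes back at 14. The C4 hydroxyl would first be silylated (TESOTf, 2,6-lutidine, CH2Cl2, −78 °C) to give (4S,5S,9R)-4-tetradecyl-9-[(triethylsilyl)oxy]-1,3-dioxaspiro[4.4]non-7-ene-2,6-dione F2, which cannot form the C4 alkoxide. Methanolysis (K2CO3, MeOH, 0 °C) should then give (4R,5S)-5-hydroxy-5-[(1S)-1-hydroxypentadecyl]-4-[(triethylsilyl)oxy]cyclopent-2-en-1-one F3. Desilylation under non-basic conditions (HF·pyridine, THF, 0 °C) would return triol 14.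

Further compounds
F0 | step 6 | none | none
F1 | step 4 | racemic 3-(1-hydroxypentadecyl)-4H-pyran-4-one | CCCCCCCCCCCCCCC(O)C1=COC=CC1=O
F2 | step 7 | (4S,5S,9R)-4-tetradecyl-9-[(triethylsilyl)oxy]-1,3-dioxaspiro[4.4]non-7-ene-2,6-dione | CCCCCCCCCCCCCC[C@@H]1OC(=O)O[C@@]12C(=O)C=C[C@H]2O[Si](CC)(CC)CC
F3 | step 7 | (4R,5S)-5-hydroxy-5-[(1S)-1-hydroxypentadecyl]-4-[(triethylsilyl)oxy]cyclopent-2-en-1-one | CCCCCCCCCCCCCC[C@H](O)[C@@]1(O)C(=O)C=C[C@H]1O[Si](CC)(CC)CC
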